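The constants were drawn at random within sensible limits; no experiment stands behind them.

Count the acid and this flask ends with 4.20 mM more than it can absorb; that number carries the whole reckoning.

    nucleophile + acid set free ⇌ idle adduct, settled at all times (K1 = 110 M⁻¹)
    acid set free + free base ⇌ salt of the base (K2 = 1.0 × 10⁶ M⁻¹, k2 = 120 M⁻¹ h⁻¹)
    acid set free + scavenger → scavenged by-product (k3 = 97 M⁻¹ h⁻¹)
    electrophile + nucleophile → acid set free + target (k4 = 15 M⁻¹ h⁻¹)
    nucleophile + acid set free ⇌ protonated nucleophile, settled at all times (K5 = 580 M⁻¹)

electrophile 21 mM; free base 21.0 mM; protonated nucleophile 21.0 mM; scavenger 16.8 mM; time 10 d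

- amounts and yields of acid set free count idle adduct too
- run time (flask): 10 d

* part of the electrophile that has reacted at 10 d
* share of free nucleophile in free nucleophile and protonated nucleophile together, at 10 d

Here is the count. The protonated nucleophile brings 21.0 mM of acid and full reaction of the electrophile sets free 21 mM more, while free base and scavenger together take up 37.8 mM. Acid brought plus acid made, minus that capacity, is the acid surplus. You may object that the salt of the base could hand its acid back, but 1.0 × 10⁶ M⁻¹ stands far above 580 M⁻¹, so the count stands.

Does the surplus stop the reaction? Work with f, the fraction of electrophile left. Electrophile and nucleophile are charged equally and go one for one, so the nucleophile in its forms together is f times 21 mM. Its free part is that pool divided by a slowing factor: one plus 690 M⁻¹ times [acid set free]. The reciprocal of f therefore climbs in a straight line, at 0.315 h⁻¹ divided by that factor.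

Charge the whole run at the full surplus: the factor is 3.90, and f ends at 4.90 %.

But that overstates the acid. Acid not yet made and acid held by the pool can each reach f times 21 mM, so [acid set free] stands near 2.14 mM, below the surplus. The factor falls to 2.48 and f to 3.17 %. That is a rough figure, since one acid level stands for a changing one, but I commit to it. With [acid set free] then near 2.87 mM, the free share is one over one plus 580 M⁻¹ times that, 37.5 %, and the protonated nucleophile is the resting state.

The forecast gave 97 % (96 % to 98 %) and 35 % (30 % to 42 %), saying the reaction “slows as leftover acid ties up the remaining nucleophile”, and its share lies below mine.

This flask gives 96.9 % reacted and 35.6 % free. Left until 100 d, it holds 4.04 mM of free acid, a little less than the surplus. Now take the neighbour flask with 42 mM of scavenger: its surplus comes to −21.0 mM, below zero, so charge its whole run at a factor of one, and the reciprocal of f climbs at 0.315 h⁻¹, leaving 1.31 %. That neighbour flask ends with 1.33 % of its electrophile.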